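## Analysis of the target

The target is a biflavone of the robustaflavone type. A 5-hydroxy-7-methoxychromone (the methoxychromone unit) carries at C2 a 4-methoxyphenyl ring (the central anisole ring). The carbon of that ring ortho to its methoxy group is bonded to C6 of an intact acacetin unit (5,7-dihydroxy-4'-methoxyflavone). There is no stereocentre; the biaryl axis between C6 and the anisole ring carries three ortho oxygen substituents, but the target is written without an axial descriptor, so it is assumed that the axis needs no control. Three free phenols, two of them chelated to the C4 carbonyls, must end up distinct from three methyl ethers, so no unselective demethylation is allowed late in the route. The pyranones open in hot aqueous alkali, and strong protic acid could move the aryl group from C6 to C8 by ring opening and reclosure. The difficulties are the C6 versus C8 regiochemistry on ring A of the acacetin unit, the tri-ortho-substituted biaryl bond, the 5-OH/7-OMe pattern of the methoxychromone unit, and the low solubility of biflavones. The strategy rests on the pyranone of the methoxychromone unit. Its C4 carbonyl and its C2=C3 pair hang on the anisole ring through C2. Its benzo ring has oxygen on both carbons next to C4a and a methoxy group para to C4a. Taking out C4 as carbon monoxide and C2=C3 as an aryl alkyne therefore leaves a mirror-symmetric 2-iodo-5-methoxyresorcinol.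

## Retrosynthetic reasoning

**20 to 19.** The two O–benzyl bonds on O5 and O7 of the acacetin unit are cut last. Benzyl is chosen because it masks both phenols through the palladium steps and the desilylation, and it can be removed by hydrogenolysis without touching any methyl ether. The forward step only has to spare the two C2=C3 bonds.

**19 to 10, 15 and 16.** The pyranone of the methoxychromone unit is cut at C4a–C4, C4–C3 and O1–C2. This gives terminal alkyne 10, iodoresorcinol 15 and carbon monoxide 16. The cut is made here because this is the only ring in the molecule whose benzo part is symmetric once C4 is removed. Either hydroxyl of 15 can close the ring, and the other becomes the free 5-OH, so the 5-OH/7-OMe pattern needs no protecting group and no selective demethylation. The cut is also convergent: the whole acacetin unit arrives in 10. The forward reaction must carbonylate before it alkynylates and must close the six-membered ring, not the five-membered one.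

**10 to 9.** The C(sp)–Si bond is cut. The alkyne is carried as its triisopropylsilyl derivative because a trimethylsilyl alkyne would be partly cleaved by the aqueous base of the biaryl coupling, and the freed alkyne would then couple with the aryl iodide.

**9 to 4 and 8.** The biaryl bond between C6 of the flavone and the anisole ring is cut, with the halide on the flavone (iodide 4) and boron on the anisole (boronate 8). This polarity is chosen because C6 of the flavone can be iodinated selectively, whereas the anisole piece is easily borylated. The forward coupling has to form a tri-ortho-substituted biaryl.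

**4 to 3, 2 and 1.** The benzyl ethers and the C6–I bond are removed in an order fixed by regiochemistry. Acacetin 1 is benzylated first at the non-chelated O7 to give 2. Iodination of 2, with its 5-OH still free, is directed to the ortho carbon C6 and gives 3. Only then is O5 benzylated to give 4. Iodination after the second benzylation would go to C8.

**8 to 7, 5 and 6.** The C–B bond of 8 goes back to the C–Br bond of 7. The aryl–alkyne bond of 7 goes back to the C–I bond of dihalide 5 and silylacetylene 6. The iodide reacts before the bromide, so the two halogens are used in sequence without protection.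

**15 to 14, 12 and 11.** The two hydroxyls of 15 are masked as methoxymethyl ethers in 14. The C–I bond of 14 is traced to aryllithium 13, formed by deprotonation of 12 between its two acetal oxygens. Compound 12 comes from 5-methoxyresorcinol 11. Directed lithiation is chosen over direct iodination of 11 because it fixes the iodine between the two oxygens.

## Alternatives that were turned down

**Alternative 1:** Both pyranones are disconnected at C2–C3, in two directions from the central biaryl. In the forward key step, base would enolise both acetyl groups of bis-ester A2, and two O-to-C aroyl shifts (double Baker–Venkataraman rearrangement) would give bis(1,3-diketone) A1 with both ring-closing phenols freed. Acid would then close both rings.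
- For: the chemistry is classical, needs no pressurised gas and no transition metal, and has no benzofuran side path. It makes both heterocycles in one operation, and on these points it is stronger than the chosen route.
- Against: A2 is a hexasubstituted biaryl acetophenone in which acetyl, acyloxy, two benzyloxy groups and the aryl group must be placed in a fixed order. The C6/C8 problem is thus only moved to telling apart three oxygens of an aryl-phloroacetophenone.
- Against: two different esters have to be installed on two different phenols.
- Against: the 5-oxygen of the methoxychromone unit must travel as a methyl ether, because a free hydroxyl would be acylated. A selective peri-demethylation is then needed at the end.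
- Against: the acacetin unit is built from scratch although it can be bought.
- Comparison: the chosen route offers a short, convergent assembly and sets the 5-OH/7-OMe pattern by symmetry.

**Alternative 2:** The phloroglucinol ring of the acacetin unit is disconnected at its C5–C6 bond to an acyclic triketide. In the forward key step, strong base would make the benzylic carbon of triketo ester A4 attack the ester carbon. Enolisation would then give aryl-phloroglucinol A3.
- For: the aryl group sits between two hydroxyls by construction, so neither a hindered cross-coupling nor a regioselective halogenation is needed. On the biaryl bond it is stronger than the chosen route.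
- Against: A3 is far from the target, and both chromones still have to be built.
- Against: when the acacetin pyranone is closed on A3, the hydroxyl next to the aryl group and the remote one compete. The 6-aryl/8-aryl question therefore returns.
- Against: the benzylic C–H is the least acidic position of A4. The cyclisation needs a polyanion and competes with aldol closure and with pyranone formation through oxygen.
- Comparison: the chosen route accepts a hindered Suzuki coupling and in exchange buys the acacetin ring ready-made and leaves one step after the key step.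

**Alternative 3:** The benzo ring of the methoxychromone unit is disconnected at C4a–C5 and C8–C8a. In the forward key step, Brassard diene A6 would add across C5=C6 of sulfinylpyranone A7. Loss of benzenesulfenic acid and methanol would aromatise the adduct to chromone A5.
- For: the polarity of the diene fixes 5-OH and 7-OMe directly, and no carbon monoxide is used. On the oxygen pattern it is as good as the chosen route.
- Against: A7 is an unusual heterocycle that needs its own multistep synthesis.
- Against: C5=C6 of a 4-pyranone is a vinylogous ester double bond and a poor dienophile, even with the sulfinyl group.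
- Against: A5 carries only a tris(benzyloxy)phenyl ring where the acacetin unit should be. The whole second chromone, with its C6/C8 problem, would still have to be built on a hindered ring after the key step.
- Comparison: the chosen route solves the oxygen pattern by the symmetry of 15 and finishes one step after the key step.

Key step: step 11

## Route

**Step 1**
Reactants: 1 acacetin
Product: 2 7-(benzyloxy)-5-hydroxy-2-(4-methoxyphenyl)-4H-chromen-4-one
Conditions: BnBr (1.1 equiv), K2CO3, acetone, reflux
Reagents that add atoms: benzyl bromide, BrCc1ccccc1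
Why: Williamson ether synthesis; the 7-OH is the more acidic, non-chelated phenol, while the 5-OH is held in a hydrogen bond to the C4 carbonyl, so one equivalent of halide should alkylate O7 only.

**Step 2**
Reactants: 2 7-(benzyloxy)-5-hydroxy-2-(4-methoxyphenyl)-4H-chromen-4-one
Product: 3 7-(benzyloxy)-5-hydroxy-6-iodo-2-(4-methoxyphenyl)-4H-chromen-4-one
Conditions: NIS (1.05 equiv), DMF, rt, dark
Reagents that add atoms: N-iodosuccinimide, O=C1CCC(=O)N1I
Why: Electrophilic aromatic iodination; in 5-hydroxy-7-alkoxyflavones the free chelated 5-OH directs iodine to its ortho carbon C6, whereas 5-O-alkylated flavones react at C8, which is why this step precedes the second benzylation; the anisyl ring, conjugated to the enone, is much less activated.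

**Step 3**
Reactants: 3 7-(benzyloxy)-5-hydroxy-6-iodo-2-(4-methoxyphenyl)-4H-chromen-4-one
Product: 4 5,7-bis(benzyloxy)-6-iodo-2-(4-methoxyphenyl)-4H-chromen-4-one
Conditions: BnBr, Cs2CO3, nBu4NI (cat.), DMF, 60 °C
Reagents that add atoms: benzyl bromide, BrCc1ccccc1
Why: Williamson ether synthesis on the chelated, flanked 5-OH, which needs the caesium phenoxide in a dipolar solvent; the aryl iodide and the pyranone are inert to carbonate.

**Step 4**
Reactants: 5 2-bromo-4-iodoanisole; 6 ethynyltri(propan-2-yl)silane
Product: 7 [(3-bromo-4-methoxyphenyl)ethynyl]tri(propan-2-yl)silane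
Conditions: PdCl2(PPh3)2 (2 mol %), CuI (4 mol %), Et3N, THF, rt
Reagents that add atoms: none
Why: Sonogashira coupling; oxidative addition into C–I is far faster than into C–Br at room temperature, so only the iodide para to the methoxy group should react.

**Step 5**
Reactants: 7 [(3-bromo-4-methoxyphenyl)ethynyl]tri(propan-2-yl)silane
Product: 8 {[4-methoxy-3-(4,4,5,5-tetramethyl-1,3,2-dioxaborolan-2-yl)phenyl]ethynyl}tri(propan-2-yl)silane
Conditions: B2pin2, Pd(dppf)Cl2 (3 mol %), KOAc, 1,4-dioxane, 90 °C
Reagents that add atoms: bis(pinacolato)diboron, CC1(C)OB(OC1(C)C)B1OC(C)(C)C(C)(C)O1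
Why: Miyaura borylation of the aryl bromide; the weak acetate base leaves the silyl alkyne intact and prevents the boronate from coupling with unreacted bromide.

**Step 6**
Reactants: 4 5,7-bis(benzyloxy)-6-iodo-2-(4-methoxyphenyl)-4H-chromen-4-one; 8 {[4-methoxy-3-(4,4,5,5-tetramethyl-1,3,2-dioxaborolan-2-yl)phenyl]ethynyl}tri(propan-2-yl)silane
Product: 9 5,7-bis(benzyloxy)-6-{2-methoxy-5-[(triisopropylsilyl)ethynyl]phenyl}-2-(4-methoxyphenyl)-4H-chromen-4-one
Conditions: Pd(OAc)2 (5 mol %), SPhos (10 mol %), K3PO4, 8 (1.5 equiv), toluene–H2O (10:1), 90 °C
Reagents that add atoms: none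
Why: Suzuki–Miyaura coupling; a bulky dialkylbiarylphosphine is used because the new biaryl bond has three ortho substituents; the triisopropylsilyl alkyne, the benzyl ethers and the pyranone tolerate aqueous phosphate.

**Step 7**
Reactants: 9 5,7-bis(benzyloxy)-6-{2-methoxy-5-[(triisopropylsilyl)ethynyl]phenyl}-2-(4-methoxyphenyl)-4H-chromen-4-one
Product: 10 5,7-bis(benzyloxy)-6-(5-ethynyl-2-methoxyphenyl)-2-(4-methoxyphenyl)-4H-chromen-4-one
Conditions: nBu4NF, THF, 0 °C to rt
Reagents that add atoms: none
Why: Fluoride-induced cleavage of the C(sp)–Si bond (protodesilylation); benzyl ethers and the flavone are stable to fluoride at this temperature.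

**Step 8**
Reactants: 11 5-methoxyresorcinol
Product: 12 1-methoxy-3,5-bis(methoxymethoxy)benzene
Conditions: MOMCl (2.5 equiv), iPr2NEt, CH2Cl2, 0 °C to rt
Reagents that add atoms: chloromethyl methyl ether, COCCl
Why: O-alkylation of both phenols to methoxymethyl ethers, which mask the acidic protons and serve as directing groups for the next step.

**Step 9**
Reactants: 12 1-methoxy-3,5-bis(methoxymethoxy)benzene
Product: 14 2-iodo-5-methoxy-1,3-bis(methoxymethoxy)benzene, via aryllithium 13 (not isolated)
Conditions: n-BuLi, THF, 0 °C; then I2, −78 °C to rt
Reagents that add atoms: iodine, II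
Why: Directed ortho-metalation; the proton between the two chelating acetal oxygens is the most acidic and best coordinated, more so than those between an acetal and the methoxy group, and iodine traps aryllithium 13 at that carbon.

**Step 10**
Reactants: 14 2-iodo-5-methoxy-1,3-bis(methoxymethoxy)benzene
Product: 15 2-iodo-5-methoxybenzene-1,3-diol
Conditions: HCl (0.2 equiv), MeOH, rt, dark; used at once
Reagents that add atoms: none
Why: Acid-catalysed acetal exchange with methanol frees both phenols; the acid is kept catalytic and the temperature low to avoid ipso protonation of the electron-rich iodoarene.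

**Step 11**
Reactants: 10 5,7-bis(benzyloxy)-6-(5-ethynyl-2-methoxyphenyl)-2-(4-methoxyphenyl)-4H-chromen-4-one; 15 2-iodo-5-methoxybenzene-1,3-diol; 16 carbon monoxide
Product: 19 5,7-bis(benzyloxy)-6-[5-(5-hydroxy-7-methoxy-4-oxo-4H-chromen-2-yl)-2-methoxyphenyl]-2-(4-methoxyphenyl)-4H-chromen-4-one, via ynone 17 (not isolated), via enaminone 18 (not isolated)
Conditions: PdCl2(PPh3)2 (5 mol %), CO (10 bar), 15 (1.3 equiv), Et2NH–DMF (1:2), 90 °C
Reagents that add atoms: none
Why: PdCl2(PPh3)2, a divalent palladium precatalyst, should be reduced in the amine/CO medium to zerovalent palladium, which inserts into the C–I bond of 15, and CO then inserts to give an aroylpalladium iodide. The amine delivers the acetylide of 10 to palladium, and reductive elimination forms ynone 17, which creates the C4a–C4 and C4–C3 bonds. Et2NH adds to the ynone in conjugate fashion to give enaminone 18; one of the two ortho hydroxyls then attacks the amine-bearing carbon and expels Et2NH, an addition–elimination that is 6-endo with respect to the original triple bond and forms O1–C2. The closest known reaction type is the palladium-catalysed carbonylative Sonogashira annulation of ortho-iodophenols with terminal aryl alkynes to flavones in a secondary amine. No stereocentre is formed. Three selectivities are needed: carbonylation before alkynylation (direct coupling would end in a 2-arylbenzofuran), favoured by CO pressure and the absence of CuI; 6-endo closure, not 5-exo closure to an aurone, secured by the enaminone, whose electrophilic carbon is the one that bears the aryl group; and the choice of hydroxyl, which does not arise because 15 has a mirror plane through C2 and C5, so the hydroxyl left over becomes the chelated 5-OH. The benzyl ethers and the pyranone of the acacetin unit in 10 offer no reactive site under these conditions, and 10 carries no second halide.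

**Step 12**
Reactants: 19 5,7-bis(benzyloxy)-6-[5-(5-hydroxy-7-methoxy-4-oxo-4H-chromen-2-yl)-2-methoxyphenyl]-2-(4-methoxyphenyl)-4H-chromen-4-one
Product: 20 5,7-dihydroxy-6-[5-(5-hydroxy-7-methoxy-4-oxo-4H-chromen-2-yl)-2-methoxyphenyl]-2-(4-methoxyphenyl)-4H-chromen-4-one (target)
Conditions: H2 (1 atm), Pd/C (10 %), THF–MeOH, rt
Reagents that add atoms: none
Why: Catalytic hydrogenolysis of the two benzyl aryl ethers; the aryl-conjugated C2=C3 bonds of flavones resist hydrogenation at atmospheric pressure, and the three methyl ethers are untouched.

## Compound list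

1 | acacetin (5,7-dihydroxy-2-(4-methoxyphenyl)-4H-chromen-4-one) | COc1ccc(-c2cc(=O)c3c(O)cc(O)cc3o2)cc1 | starting material
2 | 7-(benzyloxy)-5-hydroxy-2-(4-methoxyphenyl)-4H-chromen-4-one | COc1ccc(-c2cc(=O)c3c(O)cc(OCc4ccccc4)cc3o2)cc1 | intermediate
3 | 7-(benzyloxy)-5-hydroxy-6-iodo-2-(4-methoxyphenyl)-4H-chromen-4-one | COc1ccc(-c2cc(=O)c3c(O)c(I)c(OCc4ccccc4)cc3o2)cc1 | intermediate
4 | 5,7-bis(benzyloxy)-6-iodo-2-(4-methoxyphenyl)-4H-chromen-4-one | COc1ccc(-c2cc(=O)c3c(OCc4ccccc4)c(I)c(OCc4ccccc4)cc3o2)cc1 | intermediate
5 | 2-bromo-4-iodoanisole | COc1ccc(I)cc1Br | starting material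
6 | ethynyltri(propan-2-yl)silane (triisopropylsilylacetylene) | C#C[Si](C(C)C)(C(C)C)C(C)C | starting material
7 | [(3-bromo-4-methoxyphenyl)ethynyl]tri(propan-2-yl)silane | COc1ccc(C#C[Si](C(C)C)(C(C)C)C(C)C)cc1Br | intermediate
8 | {[4-methoxy-3-(4,4,5,5-tetramethyl-1,3,2-dioxaborolan-2-yl)phenyl]ethynyl}tri(propan-2-yl)silane | COc1ccc(C#C[Si](C(C)C)(C(C)C)C(C)C)cc1B1OC(C)(C)C(C)(C)O1 | intermediate
9 | 5,7-bis(benzyloxy)-6-{2-methoxy-5-[(triisopropylsilyl)ethynyl]phenyl}-2-(4-methoxyphenyl)-4H-chromen-4-one | COc1ccc(-c2cc(=O)c3c(OCc4ccccc4)c(-c4cc(C#C[Si](C(C)C)(C(C)C)C(C)C)ccc4OC)c(OCc4ccccc4)cc3o2)cc1 | intermediate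
10 | 5,7-bis(benzyloxy)-6-(5-ethynyl-2-methoxyphenyl)-2-(4-methoxyphenyl)-4H-chromen-4-one | COc1ccc(-c2cc(=O)c3c(OCc4ccccc4)c(-c4cc(C#C)ccc4OC)c(OCc4ccccc4)cc3o2)cc1 | intermediate
11 | 5-methoxyresorcinol (5-methoxybenzene-1,3-diol) | COc1cc(O)cc(O)c1 | starting material
12 | 1-methoxy-3,5-bis(methoxymethoxy)benzene | COCOc1cc(OC)cc(OCOC)c1 | intermediate
13 | [4-methoxy-2,6-bis(methoxymethoxy)phenyl]lithium | COCOc1cc(OC)cc(OCOC)c1[Li] | intermediate
14 | 2-iodo-5-methoxy-1,3-bis(methoxymethoxy)benzene | COCOc1cc(OC)cc(OCOC)c1I | intermediate
15 | 2-iodo-5-methoxybenzene-1,3-diol | COc1cc(O)c(I)c(O)c1 | intermediate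
16 | carbon monoxide | [C-]#[O+] | starting material
17 | 5,7-bis(benzyloxy)-6-{5-[3-(2,6-dihydroxy-4-methoxyphenyl)-3-oxoprop-1-yn-1-yl]-2-methoxyphenyl}-2-(4-methoxyphenyl)-4H-chromen-4-one | COc1ccc(-c2cc(=O)c3c(OCc4ccccc4)c(-c4cc(C#CC(=O)c5c(O)cc(OC)cc5O)ccc4OC)c(OCc4ccccc4)cc3o2)cc1 | intermediate
18 | 5,7-bis(benzyloxy)-6-{5-[(1E)-1-(diethylamino)-3-(2,6-dihydroxy-4-methoxyphenyl)-3-oxoprop-1-en-1-yl]-2-methoxyphenyl}-2-(4-methoxyphenyl)-4H-chromen-4-one (drawn as the E isomer; the push–pull double bond isomerises readily and its geometry has no bearing on the closure) | COc1ccc(-c2cc(=O)c3c(OCc4ccccc4)c(-c4cc(/C(=C\C(=O)c5c(O)cc(OC)cc5O)N(CC)CC)ccc4OC)c(OCc4ccccc4)cc3o2)cc1 | intermediate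
19 | 5,7-bis(benzyloxy)-6-[5-(5-hydroxy-7-methoxy-4-oxo-4H-chromen-2-yl)-2-methoxyphenyl]-2-(4-methoxyphenyl)-4H-chromen-4-one | COc1ccc(-c2cc(=O)c3c(OCc4ccccc4)c(-c4cc(-c5cc(=O)c6c(O)cc(OC)cc6o5)ccc4OC)c(OCc4ccccc4)cc3o2)cc1 | intermediate
20 | 5,7-dihydroxy-6-[5-(5-hydroxy-7-methoxy-4-oxo-4H-chromen-2-yl)-2-methoxyphenyl]-2-(4-methoxyphenyl)-4H-chromen-4-one | COc1ccc(-c2cc(=O)c3c(O)c(-c4cc(-c5cc(=O)c6c(O)cc(OC)cc6o5)ccc4OC)c(O)cc3o2)cc1 | target

## Step count and least certain steps

Total: 12 steps. Longest linear sequence: 7 steps (steps 1, 2, 3, 6, 7, 11, 12).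

**Step 11 (key step).**
- Risk: oxidative addition into the electron-rich, doubly ortho-substituted iodide is slow, so alkynylation may run ahead of CO insertion and end in a benzofuran by 5-endo closure.
- Risk: the amine may capture the aroylpalladium species as a diethylamide.
- Risk: the free iodoresorcinol may lose iodine or oxidise in the basic medium.
- Fallback: this sets out from 12 and 10 and puts the carbonyl carbon on the resorcinol ring beforehand, so no CO is used. Compound 12 would be lithiated as in step 9 and aryllithium 13 quenched with CO2 to give 4-methoxy-2,6-bis(methoxymethoxy)benzoic acid F1. 1-Chloro-N,N,2-trimethylprop-1-en-1-amine in CH2Cl2 at 0 °C would convert it under neutral conditions into 4-methoxy-2,6-bis(methoxymethoxy)benzoyl chloride F2. This would be coupled at once with alkyne 10 (PdCl2(PPh3)2, CuI, Et3N, THF, rt; acyl Sonogashira coupling) to give the bis(methoxymethyl) ynone 5,7-bis(benzyloxy)-6-{5-[3-(4-methoxy-2,6-bis(methoxymethoxy)phenyl)-3-oxoprop-1-yn-1-yl]-2-methoxyphenyl}-2-(4-methoxyphenyl)-4H-chromen-4-one F3. Brief HCl in MeOH would free the two phenols to give ynone 17, and Et2NH in EtOH would close the pyranone through 18. The route is rejoined at 19.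

**Step 6.**
- Risk: transmetalation at a centre that becomes tri-ortho-substituted is slow, so protodeboronation of the ortho-methoxy boronate and hydrodeiodination of 4 may win.
- Fallback: this sets out from bromide 7 and iodide 4 and replaces boron by zinc. Bromine–lithium exchange on 7 (n-BuLi, THF, −78 °C) would give {2-methoxy-5-[(triisopropylsilyl)ethynyl]phenyl}lithium F4. ZnCl2 would convert it into {2-methoxy-5-[(triisopropylsilyl)ethynyl]phenyl}zinc chloride F5. Negishi coupling with 4 (Pd(OAc)2, SPhos, THF, 60 °C) tolerates the pyranone carbonyl and is well suited to hindered biaryls. The route is rejoined at 9.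

**Step 10.**
- Risk: the acid needed for acetal cleavage may protonate the very electron-rich ring at the iodine-bearing carbon and cause loss of iodine; the free diol may also oxidise in air and light.
- Fallback: this sets out from 11 and avoids protecting groups and acid altogether. Compound 11 would be iodinated directly with I2 and NaHCO3 in water at 0 °C, the conditions known to place iodine between the two hydroxyls of resorcinol. The product would be purified from any 4-iodo isomer. The route is rejoined at 15.

**Step 12.**
- Risk: hydrogenolysis of the flanked 5-O-benzyl ether may stall because the biflavone is poorly soluble, and forcing conditions may begin to saturate a C2=C3 bond.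
- Fallback: this sets out from 19 and replaces hydrogenolysis by Lewis-acid ether cleavage. BCl3 with pentamethylbenzene as benzyl cation scavenger in CH2Cl2 at −78 °C removes aryl benzyl ethers and leaves methyl ethers that are not peri to a carbonyl. The route is rejoined at 20.

## Further compounds

F1 | step 11 | 4-methoxy-2,6-bis(methoxymethoxy)benzoic acid | COCOc1cc(OC)cc(OCOC)c1C(=O)O
F2 | step 11 | 4-methoxy-2,6-bis(methoxymethoxy)benzoyl chloride | COCOc1cc(OC)cc(OCOC)c1C(=O)Cl
F3 | step 11 | 5,7-bis(benzyloxy)-6-{5-[3-(4-methoxy-2,6-bis(methoxymethoxy)phenyl)-3-oxoprop-1-yn-1-yl]-2-methoxyphenyl}-2-(4-methoxyphenyl)-4H-chromen-4-one | COc1ccc(-c2cc(=O)c3c(OCc4ccccc4)c(-c4cc(C#CC(=O)c5c(OCOC)cc(OC)cc5OCOC)ccc4OC)c(OCc4ccccc4)cc3o2)cc1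
F4 | step 6 | {2-methoxy-5-[(triisopropylsilyl)ethynyl]phenyl}lithium | COc1ccc(C#C[Si](C(C)C)(C(C)C)C(C)C)cc1[Li]
F5 | step 6 | {2-methoxy-5-[(triisopropylsilyl)ethynyl]phenyl}zinc chloride | COc1ccc(C#C[Si](C(C)C)(C(C)C)C(C)C)cc1[Zn]Cl
F0 | step 10 | none | none
F0 | step 12 | none | none
A1 | alternative 1 | 1-{2,4-bis(benzyloxy)-6-hydroxy-3-[5-(3-(2-hydroxy-4,6-dimethoxyphenyl)-3-oxopropanoyl)-2-methoxyphenyl]phenyl}-3-(4-methoxyphenyl)propane-1,3-dione | COc1ccc(C(=O)CC(=O)c2c(O)cc(OCc3ccccc3)c(-c3cc(C(=O)CC(=O)c4c(O)cc(OC)cc4OC)ccc3OC)c2OCc2ccccc2)cc1
A2 | alternative 1 | 2-acetyl-3,5-bis(benzyloxy)-4-{5-[(2-acetyl-3,5-dimethoxyphenoxy)carbonyl]-2-methoxyphenyl}phenyl 4-methoxybenzoate | COc1ccc(C(=O)Oc2cc(OCc3ccccc3)c(-c3cc(C(=O)Oc4cc(OC)cc(OC)c4C(C)=O)ccc3OC)c(OCc3ccccc3)c2C(C)=O)cc1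
A3 | alternative 2 | 2-(5-bromo-2-methoxyphenyl)benzene-1,3,5-triol | COc1ccc(Br)cc1-c1c(O)cc(O)cc1O
A4 | alternative 2 | methyl 6-(5-bromo-2-methoxyphenyl)-3,5-dioxohexanoate | COC(=O)CC(=O)CC(=O)Cc1cc(Br)ccc1OC
A5 | alternative 3 | 5-hydroxy-7-methoxy-2-{4-methoxy-3-[2,4,6-tris(benzyloxy)phenyl]phenyl}-4H-chromen-4-one | COc1cc(O)c2c(=O)cc(-c3ccc(OC)c(-c4c(OCc5ccccc5)cc(OCc5ccccc5)cc4OCc4ccccc4)c3)oc2c1
A6 | alternative 3 | 1,3-dimethoxy-1-(trimethylsilyloxy)buta-1,3-diene (Brassard diene) | COC(=C)C=C(OC)O[Si](C)(C)C
A7 | alternative 3 | 2-{4-methoxy-3-[2,4,6-tris(benzyloxy)phenyl]phenyl}-5-(phenylsulfinyl)-4H-pyran-4-one (racemic at sulfur) | O=c1cc(-c2ccc(OC)c(-c3c(OCc4ccccc4)cc(OCc4ccccc4)cc3OCc3ccccc3)c2)occ1S(=O)c1ccccc1
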